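The rate constants are those of an exercise; the rest is arithmetic.

**The task.** Count the Z. X takes one Z to become D, D takes a second Z to become Q, and each addition releases one E. Q then leaves towards L and, with E, towards Q.E.

    X + Z → D + E (k1 = 13.5 L mol⁻¹ s⁻¹)
    Q ⇌ L (K2 = 1.9, k2 = 0.0166 s⁻¹)
    Q + E → Q.E (k3 = 2.13 L mol⁻¹ s⁻¹)
    Z + D → Q + E (k4 = 8.31 L mol⁻¹ s⁻¹)

| setting | ash | maple | birch | alder | cedar |
|---|---|---|---|---|---|
| X | 10 mM | 10 mM | 10 mM | 10 mM | 10 mM |
| Z | 4.00 mM | 8.00 mM | 15.0 mM | 30.0 mM | 60.0 mM |
| time | 1.0 min | 1.0 min | 1.0 min | 1.0 min | 1.0 min |

* amount of Q at the end, in percent of the X charged for ash, maple, birch, alder, cedar, in this order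
* how that number moves from the first to the last of them (rises, then falls / falls, then rises / falls all the way / rises all the way / hardly changes)

- "hardly changes" means that all values lie within two and a half points (for a concentration: within two and a half percent of the largest)
- run time (ash): 1.0 min

**Dropping time.** Dividing the first addition's rate by the second's cancels Z and leaves S·X/D, where S = 1.62 is the selectivity factor, the first rate constant over the second. Integrating D against X, with no clock needed, this ratio reaches one when X has fallen to a fraction 0.283 of its charge. Z spent by then is the crossover charge, 9.74 mM.

**The ladder.** In cedar, X has a half-life of 0.0143 min and D one of 0.0232 min, taken at the Z charged. In ash, X starts with a slower half-life of 0.214 min. Next, for cedar, comes capture of Q by E, reckoned at the 20.0 mM of E that two full additions release, though capture uses E up as it goes: a half-life of 0.271 min. Slower still is Q going to L, forward step alone, at 0.696 min, which fits within the 1.0 min run. So in cedar we expect Q to form faster than it drains, and to stand draining for most of the run.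

**Our reckoning.** Ash and maple hold less Z than the crossover charge, so we expect the first addition to lead to the end. The two additions together need 20.0 mM of Z. Alder and cedar hold more than that, so we expect extra Z there to bring Q forward and lengthen its drain. We commit to a rise followed by a fall, with the turn near that need.

**The forecast.** The forecast gave 1.9%, 4.8%, 12.5%, 14.3% and 9.4%, hence rises, then falls, holding that “cedar forms it earliest and with the most E, so it drains longest”.

**The result.** The flasks gave 1.79%, 5.21%, 12.7%, 14.4% and 10.5%, so the row rises, then falls, with the turn read at 22 mM of Z. Ash was charged with less Z than 9.74 mM; its first addition used Z faster than its second, by a factor of 8.0 at 0.0812 min, and S·X/D still stood at 3.42 at the end, with Z down to 0.0956% of its charge. Birch was charged with more, 15.0 mM, and with X at 9.14% and D at 35.9% at its end, S·X/D had fallen to 0.412.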